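**Plan**

1. Retrosynthesis: the C6 acetyl (C6–C=O bond) and the O-5 MOM group go first; the right-hand pyran ring is then opened at O1'–C2' and C4a'–C4' to a 3,5-dimethoxy-4-alkylphenol and prenal.
2. The dimethoxy benzene ring is cut at C7'–C8', C8a'–C4a' and C6'–C7' into a 4-substituted 3-methoxycyclobutenone and (triisopropylsiloxy)acetylene; the cyclobutenone is cut at C5'–C6' into an aldoketene and methoxyacetylene.
3. Feature that allows this: ring C4a'–C8a' is a benzene-1,3,5-triol triether with C6' between O-5' and O-7' and para to O-8a'. The benzannulation delivers these three oxygens differentiated, and once O-5' and O-7' are both methyl, C8' and C4a' beside O-8a' are equivalent for pyran closure.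
4. The ketene comes from (R)-3-(chromen-3-yl)butanoic acid; cutting its C–CH3 bond gives a dienyl thioester, which goes back to a chromene-3-carbaldehyde and, through O1–C2 and C3–C4, to a salicylaldehyde and prenal.
5. Forward order: left pyran ring (oxa-Michael/aldol), side chain with the stereocentre, cyclobutenone, dimethoxy benzene ring (benzannulation), right pyran ring, then acetyl and deprotection.
6. Stereochemistry: the only stereocentre is set by ligand-controlled copper-catalysed 1,4-addition of MeMgBr and carried through unchanged. Its descriptor is R up to 26 and S from 27 on only because the CIP ranking changes.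

Key step: step 12

Abbreviation and numbering: Chr = 7-methoxy-5-(methoxymethoxy)-2,2-dimethyl-2H-chromen-3-yl; unprimed locants belong to the acetyl-bearing chromene, primed locants to the dimethoxychromene.
Assumption: CuI/Tol-BINAP is taken to deliver methyl to one face, by analogy with β-aryl thioesters; whichever ligand enantiomer gives (R)-11 is used.

**Route**

Step 1
Reactants: 1 2,4,6-trihydroxybenzaldehyde
Product: 2 2,6-dihydroxy-4-methoxybenzaldehyde
Conditions: MeI (1.05 equiv), NaHCO3, DMF, 40 °C
Reagents that add atoms: iodomethane, CI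
Why: The 4-OH, para to the formyl group and not hydrogen-bonded to it, is the most acidic phenol, so hydrogencarbonate should ionise only that position for a Williamson O-methylation.

Step 2
Reactants: 2 2,6-dihydroxy-4-methoxybenzaldehyde
Product: 3 2-hydroxy-4-methoxy-6-(methoxymethoxy)benzaldehyde
Conditions: MOMCl (1.1 equiv), i-Pr2NEt, CH2Cl2, 0 °C
Reagents that add atoms: chloromethyl methyl ether, COCCl
Why: O-alkylation of one of the two equivalent ortho phenols leaves the other locked in a hydrogen bond to the aldehyde, so a second alkylation is slow and the ring is desymmetrised.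

Step 3
Reactants: 3 2-hydroxy-4-methoxy-6-(methoxymethoxy)benzaldehyde; 4 3-methylbut-2-enal (prenal)
Product: 6 7-methoxy-5-(methoxymethoxy)-2,2-dimethyl-2H-chromene-3-carbaldehyde (Chr-CHO), via oxa-Michael adduct 5 (not isolated)
Conditions: prenal (2 equiv), K2CO3, 1,4-dioxane, reflux
Reagents that add atoms: none
Why: Domino oxa-Michael addition of the phenoxide to the β-carbon of prenal, then intramolecular aldol condensation of adduct 5 onto the aryl aldehyde, should close the pyran ring (O1–C2 and C3–C4); with O-5 masked, C-alkylation of the arene by prenal is held back.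

Step 4
Reactants: 7 (diethoxyphosphoryl)acetic acid; 8 ethanethiol
Product: 9 S-ethyl 2-(diethoxyphosphoryl)ethanethioate
Conditions: DCC, DMAP (cat.), CH2Cl2, 0 °C to rt
Reagents that add atoms: none
Why: Carbodiimide-mediated (Steglich) thioesterification gives the phosphonate needed to install a thioester acceptor.

Step 5
Reactants: 6 Chr-CHO; 9 S-ethyl 2-(diethoxyphosphoryl)ethanethioate
Product: 10 S-ethyl (2E)-3-Chr-prop-2-enethioate
Conditions: NaH, THF, 0 °C to rt
Reagents that add atoms: none
Why: Horner–Wadsworth–Emmons olefination of the non-enolisable enal with the stabilised phosphonate anion should give the (E)-dienyl thioester.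

Step 6
Reactants: 10 S-ethyl (2E)-3-Chr-prop-2-enethioate
Product: 11 S-ethyl (3R)-3-Chr-butanethioate
Conditions: MeMgBr (3 equiv), CuI (5 mol %), Tol-BINAP (6 mol %, its enantiomer selected for the drawn configuration of 11), t-BuOMe, −70 °C
Reagents that add atoms: methylmagnesium bromide, C[Mg]Br
Why: Copper-catalysed asymmetric conjugate addition of a Grignard reagent to an α,β-unsaturated thioester, in which the Tol-BINAP-bound methylcopper species adds to one enantioface and sets the stereocentre as R; 1,6-addition should be disfavoured because C4 is a ring carbon shielded by the peri OMOM group and its attack would break the styrene conjugation.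

Step 7
Reactants: 11 S-ethyl (3R)-3-Chr-butanethioate
Product: 12 (3R)-3-Chr-butanoic acid
Conditions: LiOH, THF/H2O, rt; then cold dilute HCl to pH 4
Reagents that add atoms: lithium hydroxide, [Li+].[OH-]
Why: Thioester saponification (acyl substitution) is mild, the stereocentre is β to the carbonyl and cannot epimerise, and the MOM ether should survive the brief work-up at pH 4.

Step 8
Reactants: 12 (3R)-3-Chr-butanoic acid
Product: 13 (3R)-3-Chr-butanoyl chloride
Conditions: 1-chloro-N,N,2-trimethylprop-1-en-1-amine (1.2 equiv), CH2Cl2, 0 °C to rt; used crude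
Reagents that add atoms: 1-chloro-N,N,2-trimethylprop-1-en-1-amine, CC(C)=C(Cl)N(C)C
Why: Acid chloride formation with an α-chloroenamine releases no free HCl, which spares the MOM acetal and the electron-rich chromene.

Step 9
Reactants: 14 2-chloro-1,1-dimethoxyethane (chloroacetaldehyde dimethyl acetal)
Product: 16 methoxyethyne (methoxyacetylene), via sodium methoxyacetylide 15 (not isolated)
Conditions: NaNH2 (3 equiv), liquid NH3, −33 °C; then cold saturated aqueous NaCl; distilled and kept as a cold solution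
Reagents that add atoms: none
Why: Two base-induced β-eliminations (loss of HCl and of methanol) give the acetylide 15, which is protonated on quenching; the alkyne boils near 23 °C and is handled cold.

Step 10
Reactants: 13 (3R)-3-Chr-butanoyl chloride; 16 methoxyethyne
Product: 18 3-methoxy-4-[(1R)-1-Chr-ethyl]cyclobut-2-en-1-one (both C4 epimers), via aldoketene 17 (not isolated)
Conditions: 16 (4 equiv), Et3N (slow addition), CH2Cl2, 0 °C to rt, sealed flask
Reagents that add atoms: none
Why: Dehydrochlorination gives aldoketene 17, trapped in a ketene–ynol ether [2+2] cycloaddition in which the nucleophilic CH terminus of the alkyne bonds to the ketene carbonyl carbon and the oxygenated carbon to the ketene α-carbon (C5'–C6'); the new ring stereocentre is inconsequential because both epimers converge in step 12.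

Step 11
Reactants: 19 ethyne (acetylene)
Product: 22 (ethynyloxy)tri(propan-2-yl)silane [(triisopropylsiloxy)acetylene], via lithium acetylide 20 (not isolated), via lithium ethynolate 21 (not isolated)
Conditions: C2H2 (excess), n-BuLi, THF, −78 °C; t-BuOOLi (from t-BuOOH and LiN(SiMe3)2), −78 to −20 °C; i-Pr3SiOTf, −78 to 0 °C
Reagents that add atoms: tert-butyl hydroperoxide, CC(C)(C)OO; triisopropylsilyl trifluoromethanesulfonate, CC(C)[Si](C(C)C)(C(C)C)OS(=O)(=O)C(F)(F)F
Why: Oxidation of a lithium acetylide by the electrophilic oxygen of lithium tert-butyl peroxide gives the ynolate, which the hard, bulky silyl triflate should silylate on oxygen (ynolate O-silylation); the oxidation is kept below −20 °C under excess acetylene to hold back disproportionation of 20.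

Step 12
Reactants: 18 3-methoxy-4-[(1R)-1-Chr-ethyl]cyclobut-2-en-1-one; 22 (triisopropylsiloxy)acetylene
Product: 27 3-methoxy-2-[(1S)-1-Chr-ethyl]-5-[tri(propan-2-yl)silyloxy]phenol, via vinylketene 23 (not isolated), via vinylcyclobutenone 24 (not isolated), via dienylketene 25 (not isolated), via cyclohexadienone 26 (not isolated)
Conditions: 22 (2 equiv), toluene, 80 °C, then 100 °C, sealed tube
Reagents that add atoms: none
Why: Thermal 4π electrocyclic opening of 18, with the side chain rotating outward, gives methoxyvinylketene 23; its carbonyl carbon is attacked by the CH terminus of the ynol ether in a [2+2] cycloaddition that forms C7'–C8' and C8a'–C4a' (24). A second 4π opening gives dienylketene 25, whose 6π electrocyclic closure forms C6'–C7' and so closes the benzene ring; dienone 26 then tautomerises to the phenol. The closest known reaction type is the Danheiser benzannulation of cyclobutenones with siloxy- and alkoxyalkynes, including the thermal union of 3-alkoxycyclobutenones with alkoxyacetylenes to benzene-1,3,5-triol ethers. No new stereocentre remains in the product, and the existing one lies outside every reacting π-system, the outward rotation keeping its C–H away from a [1,5]-shift to the ketene. The step needs regioselectivity, which the polarity of the ynol ether secures by placing the silyloxy carbon para to the side chain, and it leaves the three oxygens as OH, OMe and OSi. It also needs the ketene to be intercepted before it dimerises or acylates the product phenol, which the excess of alkyne and the two-stage heating are meant to secure.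

Step 13
Reactants: 27 3-methoxy-2-[(1S)-1-Chr-ethyl]-5-[tri(propan-2-yl)silyloxy]phenol
Product: 28 {3,5-dimethoxy-4-[(1S)-1-Chr-ethyl]phenoxy}tri(propan-2-yl)silane
Conditions: MeI, K2CO3, acetone, 50 °C
Reagents that add atoms: iodomethane, CI
Why: Williamson O-methylation of the only free phenol; the triisopropylsilyl aryl ether should tolerate carbonate in acetone, and C6' is now flanked by two equivalent methoxy groups.

Step 14
Reactants: 28 {3,5-dimethoxy-4-[(1S)-1-Chr-ethyl]phenoxy}tri(propan-2-yl)silane
Product: 29 3,5-dimethoxy-4-[(1S)-1-Chr-ethyl]phenol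
Conditions: Bu4NF, THF, 0 °C
Reagents that add atoms: none
Why: Fluoride-induced desilylation of the aryl silyl ether releases the phenol para to the side chain without touching the MOM acetal.

Step 15
Reactants: 29 3,5-dimethoxy-4-[(1S)-1-Chr-ethyl]phenol; 4 3-methylbut-2-enal (prenal)
Product: 31 6-[(1S)-1-Chr-ethyl]-5,7-dimethoxy-2,2-dimethyl-2H-chromene, via quinone methide 30 (not isolated)
Conditions: prenal (3 equiv), pyridine, 140 °C, sealed tube
Reagents that add atoms: none
Why: Phenol–enal chromene annulation, in which aldol-type C-alkylation of an ortho carbon and loss of water give ortho-quinone methide 30, which closes by oxa-6π electrocyclisation (C4a'–C4' and O1'–C2'); the two ortho carbons are equivalent, so a single chromene should result.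

Step 16
Reactants: 31 6-[(1S)-1-Chr-ethyl]-5,7-dimethoxy-2,2-dimethyl-2H-chromene
Product: 33 1-{3-[(1S)-1-(5,7-dimethoxy-2,2-dimethyl-2H-chromen-6-yl)ethyl]-7-methoxy-5-(methoxymethoxy)-2,2-dimethyl-2H-chromen-6-yl}ethan-1-one, via C6 aryllithium 32 (not isolated)
Conditions: n-BuLi (1.3 equiv), TMEDA, THF, −20 to 0 °C; then N-methoxy-N-methylacetamide, −78 °C to rt
Reagents that add atoms: N-methoxy-N-methylacetamide, CON(C)C(C)=O
Why: Directed ortho-metalation, in which the chelating OMOM group and the adjacent OMe make C6 (the only carbon ortho to OMOM) the kinetically preferred site over C8 and C8', each flanked only by OMe and a hindered pyran oxygen; the N-methoxy-N-methylamide then acylates the aryllithium without over-addition.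

Step 17
Reactants: 33 1-{3-[(1S)-1-(5,7-dimethoxy-2,2-dimethyl-2H-chromen-6-yl)ethyl]-7-methoxy-5-(methoxymethoxy)-2,2-dimethyl-2H-chromen-6-yl}ethan-1-one
Product: 34 1-{3-[(1S)-1-(5,7-dimethoxy-2,2-dimethyl-2H-chromen-6-yl)ethyl]-5-hydroxy-7-methoxy-2,2-dimethyl-2H-chromen-6-yl}ethan-1-one (CNP0303487.1)
Conditions: HCl (0.5 M in MeOH), 0 °C to rt
Reagents that add atoms: none
Why: Acid-catalysed acetal exchange (MOM cleavage) is especially easy for an ether ortho to a carbonyl group, so dilute methanolic HCl should free the hydrogen-bonded 5-OH before the chromene double bonds are affected.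

**Compound list**

1 | 2,4,6-trihydroxybenzaldehyde | O=Cc1c(O)cc(O)cc1O | starting material
2 | 2,6-dihydroxy-4-methoxybenzaldehyde | COc1cc(O)c(C=O)c(O)c1 | intermediate
3 | 2-hydroxy-4-methoxy-6-(methoxymethoxy)benzaldehyde | COCOc1cc(OC)cc(O)c1C=O | intermediate
4 | 3-methylbut-2-enal (prenal) | CC(C)=CC=O | starting material
5 | 3-[2-formyl-5-methoxy-3-(methoxymethoxy)phenoxy]-3-methylbutanal (oxa-Michael adduct) | COCOc1cc(OC)cc(OC(C)(C)CC=O)c1C=O | intermediate
6 | 7-methoxy-5-(methoxymethoxy)-2,2-dimethyl-2H-chromene-3-carbaldehyde (Chr-CHO) | COc1cc2c(c(OCOC)c1)C=C(C=O)C(C)(C)O2 | intermediate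
7 | (diethoxyphosphoryl)acetic acid | CCOP(=O)(CC(=O)O)OCC | starting material
8 | ethanethiol | CCS | starting material
9 | S-ethyl 2-(diethoxyphosphoryl)ethanethioate | CCOP(=O)(OCC)CC(=O)SCC | intermediate
10 | S-ethyl (2E)-3-Chr-prop-2-enethioate | COc1cc2c(c(OCOC)c1)C=C(/C=C/C(=O)SCC)C(C)(C)O2 | intermediate
11 | S-ethyl (3R)-3-Chr-butanethioate | COc1cc2c(c(OCOC)c1)C=C([C@H](C)CC(=O)SCC)C(C)(C)O2 | intermediate
12 | (3R)-3-Chr-butanoic acid | COc1cc2c(c(OCOC)c1)C=C([C@H](C)CC(=O)O)C(C)(C)O2 | intermediate
13 | (3R)-3-Chr-butanoyl chloride | COc1cc2c(c(OCOC)c1)C=C([C@H](C)CC(=O)Cl)C(C)(C)O2 | intermediate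
14 | 2-chloro-1,1-dimethoxyethane (chloroacetaldehyde dimethyl acetal) | COC(CCl)OC | starting material
15 | sodium methoxyacetylide | [Na+].[C-]#COC | intermediate
16 | methoxyethyne (methoxyacetylene) | C#COC | intermediate
17 | (3R)-3-Chr-but-1-en-1-one (aldoketene) | COc1cc2c(c(OCOC)c1)C=C([C@H](C)C=C=O)C(C)(C)O2 | intermediate
18 | 3-methoxy-4-[(1R)-1-Chr-ethyl]cyclobut-2-en-1-one (both C4 epimers) | COc1cc2c(c(OCOC)c1)C=C([C@H](C)C1C(=O)C=C1OC)C(C)(C)O2 | intermediate
19 | ethyne (acetylene) | C#C | starting material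
20 | lithium acetylide | [Li+].[C-]#C | intermediate
21 | lithium ethynolate | [Li+].[O-]C#C | intermediate
22 | (ethynyloxy)tri(propan-2-yl)silane [(triisopropylsiloxy)acetylene] | C#CO[Si](C(C)C)(C(C)C)C(C)C | intermediate
23 | (3Z,5R)-3-methoxy-5-Chr-hexa-1,3-dien-1-one (vinylketene) | COc1cc2c(c(OCOC)c1)C=C([C@H](C)/C=C(OC)/C=C=O)C(C)(C)O2 | intermediate
24 | 4-[(1Z,3R)-1-methoxy-3-Chr-but-1-en-1-yl]-3-[tri(propan-2-yl)silyloxy]cyclobut-2-en-1-one (vinylcyclobutenone, both ring epimers) | COc1cc2c(c(OCOC)c1)C=C([C@H](C)/C=C(OC)/C1C(=O)C=C1O[Si](C(C)C)(C(C)C)C(C)C)C(C)(C)O2 | intermediate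
25 | (3E,5Z,7R)-5-methoxy-7-Chr-3-[tri(propan-2-yl)silyloxy]octa-1,3,5-trien-1-one (dienylketene) | COc1cc2c(c(OCOC)c1)C=C([C@H](C)/C=C(OC)/C=C(O[Si](C(C)C)(C(C)C)C(C)C)\C=C=O)C(C)(C)O2 | intermediate
26 | 5-methoxy-6-[(1R)-1-Chr-ethyl]-3-[tri(propan-2-yl)silyloxy]cyclohexa-2,4-dien-1-one (both ring epimers) | COc1cc2c(c(OCOC)c1)C=C([C@H](C)C1C(=O)C=C(O[Si](C(C)C)(C(C)C)C(C)C)C=C1OC)C(C)(C)O2 | intermediate
27 | 3-methoxy-2-[(1S)-1-Chr-ethyl]-5-[tri(propan-2-yl)silyloxy]phenol | COc1cc2c(c(OCOC)c1)C=C([C@H](C)c1c(O)cc(O[Si](C(C)C)(C(C)C)C(C)C)cc1OC)C(C)(C)O2 | intermediate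
28 | {3,5-dimethoxy-4-[(1S)-1-Chr-ethyl]phenoxy}tri(propan-2-yl)silane | COc1cc2c(c(OCOC)c1)C=C([C@H](C)c1c(OC)cc(O[Si](C(C)C)(C(C)C)C(C)C)cc1OC)C(C)(C)O2 | intermediate
29 | 3,5-dimethoxy-4-[(1S)-1-Chr-ethyl]phenol | COc1cc2c(c(OCOC)c1)C=C([C@H](C)c1c(OC)cc(O)cc1OC)C(C)(C)O2 | intermediate
30 | 3,5-dimethoxy-4-[(1S)-1-Chr-ethyl]-6-(3-methylbut-2-en-1-ylidene)cyclohexa-2,4-dien-1-one (quinone methide) | COc1cc2c(c(OCOC)c1)C=C([C@H](C)C1=C(OC)C(=CC=C(C)C)C(=O)C=C1OC)C(C)(C)O2 | intermediate
31 | 6-[(1S)-1-Chr-ethyl]-5,7-dimethoxy-2,2-dimethyl-2H-chromene | COc1cc2c(c(OCOC)c1)C=C([C@H](C)c1c(OC)cc3c(c1OC)C=CC(C)(C)O3)C(C)(C)O2 | intermediate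
32 | C6-lithio derivative of 31 (lithium on the carbon between OMOM and OMe) | COc1cc2c(c(OCOC)c1[Li])C=C([C@H](C)c1c(OC)cc3c(c1OC)C=CC(C)(C)O3)C(C)(C)O2 | intermediate
33 | 1-{3-[(1S)-1-(5,7-dimethoxy-2,2-dimethyl-2H-chromen-6-yl)ethyl]-7-methoxy-5-(methoxymethoxy)-2,2-dimethyl-2H-chromen-6-yl}ethan-1-one | COc1cc2c(c(OCOC)c1C(C)=O)C=C([C@H](C)c1c(OC)cc3c(c1OC)C=CC(C)(C)O3)C(C)(C)O2 | intermediate
34 | 1-{3-[(1S)-1-(5,7-dimethoxy-2,2-dimethyl-2H-chromen-6-yl)ethyl]-5-hydroxy-7-methoxy-2,2-dimethyl-2H-chromen-6-yl}ethan-1-one (CNP0303487.1) | COc1cc2c(c(O)c1C(C)=O)C=C([C@H](C)c1c(OC)cc3c(c1OC)C=CC(C)(C)O3)C(C)(C)O2 | target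

**Step count and risks**

Total steps: 17. Longest linear sequence: 14 (steps 1–3, 5–8, 10, 12–17); steps 4, 9 and 11 prepare reagents.

Steps most likely to fail:

1. Step 6. Methyl may be delivered to the δ-carbon (1,6-addition across the diene), the electron-rich acceptor may turn over too slowly, or facial selectivity may be poor. The fallback replaces ligand control by auxiliary control with stoichiometric organocopper; it sets out from 10 and returns at 12. Thioester 10 is saponified (LiOH, THF/H2O) to (2E)-3-Chr-prop-2-enoic acid F1. N-Acylation of (R)-4-phenyl-1,3-oxazolidin-2-one (pivaloyl chloride, Et3N, LiCl, THF) gives (4R)-3-[(2E)-3-Chr-prop-2-enoyl]-4-phenyl-1,3-oxazolidin-2-one F2. MeMgBr with CuBr·SMe2 (1.5 equiv each, THF/Me2S, −40 to −10 °C) should add to the magnesium-chelated syn-s-cis imide at the β-carbon from the face away from the phenyl group, giving (4R)-3-[(3R)-3-Chr-butanoyl]-4-phenyl-1,3-oxazolidin-2-one F3. LiOH/H2O2 then removes the auxiliary to give 12.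

2. Step 12. The alkoxyvinylketene may dimerise or acylate the product phenol before the ynol ether intercepts it, or ring opening may need temperatures at which the siloxyalkyne isomerises to a silylketene. The fallback generates the same vinylketene by base at or below room temperature instead of by electrocyclic opening; it sets out from 13 and returns at 27. Acid chloride 13 is homologated with potassium methyl malonate (MgCl2, Et3N, MeCN; decarboxylation on work-up) to methyl (5R)-5-Chr-3-oxohexanoate F4. O-Methylation (Me2SO4, Cs2CO3, DMF) gives methyl (2E,5R)-3-methoxy-5-Chr-hex-2-enoate F5, and saponification (LiOH) gives (2E,5R)-3-methoxy-5-Chr-hex-2-enoic acid F6. The α-chloroenamine of step 8 converts it to (2E,5R)-3-methoxy-5-Chr-hex-2-enoyl chloride F7. Slow addition of Et3N to F7 and 22 (3 equiv) in toluene at rt effects 1,4-dehydrochlorination to vinylketene 23, and gentle warming completes the cascade through 24–26 to 27.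

3. Step 16. Lithiation may occur at C8 or C8' instead of C6, the doubly activated allylic/benzylic C–H at the stereocentre may be deprotonated with loss of configuration, or the hindered aryllithium may be quenched by proton transfer from the amide. The fallback avoids strong base and uses phenoxide-directed electrophilic substitution; it sets out from 31 and ends at 34. The MOM group is removed first (HCl, MeOH) to give 3-[(1S)-1-(5,7-dimethoxy-2,2-dimethyl-2H-chromen-6-yl)ethyl]-7-methoxy-2,2-dimethyl-2H-chromen-5-ol F8. Magnesium-phenoxide-directed ortho-formylation (MgCl2, Et3N, paraformaldehyde, MeCN, reflux) can only reach C6, the single free carbon ortho to the phenol, and gives 3-[(1S)-1-(5,7-dimethoxy-2,2-dimethyl-2H-chromen-6-yl)ethyl]-5-hydroxy-7-methoxy-2,2-dimethyl-2H-chromene-6-carbaldehyde F9. MeMgBr (2.5 equiv, THF, 0 °C) gives 3-[(1S)-1-(5,7-dimethoxy-2,2-dimethyl-2H-chromen-6-yl)ethyl]-6-(1-hydroxyethyl)-7-methoxy-2,2-dimethyl-2H-chromen-5-ol F10 (both carbinol epimers), and MnO2 in CH2Cl2 oxidises the benzylic carbinol to 34.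

Further compounds
F1 | step 6 | (2E)-3-Chr-prop-2-enoic acid | COc1cc2c(c(OCOC)c1)C=C(/C=C/C(=O)O)C(C)(C)O2
F2 | step 6 | (4R)-3-[(2E)-3-Chr-prop-2-enoyl]-4-phenyl-1,3-oxazolidin-2-one | COc1cc2c(c(OCOC)c1)C=C(/C=C/C(=O)N1[C@H](c3ccccc3)COC1=O)C(C)(C)O2
F3 | step 6 | (4R)-3-[(3R)-3-Chr-butanoyl]-4-phenyl-1,3-oxazolidin-2-one | COc1cc2c(c(OCOC)c1)C=C([C@H](C)CC(=O)N1[C@H](c3ccccc3)COC1=O)C(C)(C)O2
F4 | step 12 | methyl (5R)-5-Chr-3-oxohexanoate | COc1cc2c(c(OCOC)c1)C=C([C@H](C)CC(=O)CC(=O)OC)C(C)(C)O2
F5 | step 12 | methyl (2E,5R)-3-methoxy-5-Chr-hex-2-enoate | COc1cc2c(c(OCOC)c1)C=C([C@H](C)C/C(OC)=C\C(=O)OC)C(C)(C)O2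
F6 | step 12 | (2E,5R)-3-methoxy-5-Chr-hex-2-enoic acid | COc1cc2c(c(OCOC)c1)C=C([C@H](C)C/C(OC)=C\C(=O)O)C(C)(C)O2
F7 | step 12 | (2E,5R)-3-methoxy-5-Chr-hex-2-enoyl chloride | COc1cc2c(c(OCOC)c1)C=C([C@H](C)C/C(OC)=C\C(=O)Cl)C(C)(C)O2
F8 | step 16 | 3-[(1S)-1-(5,7-dimethoxy-2,2-dimethyl-2H-chromen-6-yl)ethyl]-7-methoxy-2,2-dimethyl-2H-chromen-5-ol | COc1cc2c(c(O)c1)C=C([C@H](C)c1c(OC)cc3c(c1OC)C=CC(C)(C)O3)C(C)(C)O2
F9 | step 16 | 3-[(1S)-1-(5,7-dimethoxy-2,2-dimethyl-2H-chromen-6-yl)ethyl]-5-hydroxy-7-methoxy-2,2-dimethyl-2H-chromene-6-carbaldehyde | COc1cc2c(c(O)c1C=O)C=C([C@H](C)c1c(OC)cc3c(c1OC)C=CC(C)(C)O3)C(C)(C)O2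
F10 | step 16 | 3-[(1S)-1-(5,7-dimethoxy-2,2-dimethyl-2H-chromen-6-yl)ethyl]-6-(1-hydroxyethyl)-7-methoxy-2,2-dimethyl-2H-chromen-5-ol (both carbinol epimers) | COc1cc2c(c(O)c1C(C)O)C=C([C@H](C)c1c(OC)cc3c(c1OC)C=CC(C)(C)O3)C(C)(C)O2
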